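The numbers in the tables were generated by integration for substances that don't exist; scatter was added.

Amounts first: we count the charge in three pots, substrate, target and isomer of the product, since the catalyst is far less than the substrate. The flask asked about is the winter run carried on.

common to all: substrate 1.5 M; added ligand 2.4 mM
- winter: catalyst 0.76 mM (in portions, 3); the very flask that is asked about, followed so far; portions every 80 min
- dawn: catalyst 1.1 mM (in portions, 3); run made earlier; portions every 80 min
- flask: catalyst 0.76 mM (in portions, 3); the portions of catalyst follow each other after 80 min, the first at the start; time 5.0 d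

| run | time / d | target / % | isomer of the product / % |
|---|---|---|---|
| winter | 0.208 | 16.0 | 2.7 |
| winter | 0.500 | 27.9 | 6.3 |
| winter | 1.04 | 31.0 | 16.7 |
| winter | 2.50 | 26.7 | 28.4 |
| dawn | 1.25 | 27.4 | 24.9 |
| dawn | 2.50 | 23.4 | 35.9 |
| dawn | 4.00 | 22.2 | 39.5 |
| dawn | 5.00 | 20.1 | 44.3 |

(readings scatter by 1 percentage point)

- the numbers in the tables scatter by 1 percentage point (one standard deviation)
- candidate steps: substrate <-> target; target + catalyst <-> isomer of the product + catalyst; isomer of the product + catalyst <-> substrate + catalyst; catalyst + added ligand <-> idle complex

1. the target in the flask at 5.0 d, as a percentage of the substrate charged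
2. the isomer of the product in the flask at 5.0 d, as a percentage of the substrate charged
3. the substrate in the flask at 5.0 d, as a percentage of the substrate charged

We go up a ladder of times. On the lowest rung, the portions of catalyst are in by 0.111 d. On the next, target over substrate climbs in the winter run from 0.197 at 0.208 d to 0.593 at 1.04 d, and then stays level: 0.595 at 2.50 d. On the top rung the isomer creeps towards a ceiling, which we take as the last dawn reading, 44.3%. We treat the gap below that ceiling as shrinking in a pseudo-first-order way:

winter rate = ln(gap at 1.04 d / gap at 2.50 d) / time between = 0.378 d⁻¹

dawn rate, likewise = 0.670 d⁻¹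

The winter half-life, 1.83 d, is longer than the time the portions take, so we count the catalyst as charged at once.

Dawn runs 1.77 times as fast as winter on 1.45 times the catalyst. Suppose the catalyst sits mostly in the idle complex, one ligand each. Free catalyst then goes as catalyst charge / (ligand charge − catalyst charge), which is 0.463 in winter and 0.846 in dawn, a factor of 1.83. So we carry the clock rate, the isomer's rate per unit of that ratio:

clock rate = 0.815 d⁻¹

isomer at 5.0 d = ceiling − gap at 2.50 d × exp(−clock rate × ratio × 2.50 d) = 38.1%

The rest, split by 0.595, gives us 38.8% substrate and 23.1% target.

The forecast, “Taking about 0.33 per day from 28.4% at 2.5 d”, stands near our numbers but not on them, at 23.5% target, 37% isomer and 39.5% substrate.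

The flask gives 23.3% target and 38.9% substrate, and of the isomer of the product it gives 37.8%.

    substrate ⇌ target (K = 0.600, k = 0.0510 h⁻¹)
    target + catalyst ⇌ isomer of the product + catalyst, rate k2*[catalyst]*[target] forward; the back reaction follows from the equilibrium constant (K = 2.00, k = 260 M⁻¹ h⁻¹)
    isomer of the product + catalyst ⇌ substrate + catalyst, rate k3*[catalyst]*[isomer of the product] forward; the back reaction follows from the equilibrium constant (k = 180 M⁻¹ h⁻¹)
    catalyst + added ligand ⇌ idle complex, settled at all times (K = 13000 M⁻¹)

On this flask the clock rate times the ratio, 0.377 d⁻¹, put our isomer 0.30 percentage points above the flask's value. The neighbour with 4.10 mM of ligand has a ratio of 0.228, half that of this flask, so its clock rate times ratio is 0.186 d⁻¹. Its 5.0 d then corresponds to 2.46 d in this flask, and the same reckoning gives 28.1% isomer. The neighbour holds 28.5% isomer and 44.8% substrate at 5.0 d, and this flask at 2.50 d holds 27.9% isomer and 45.2% substrate.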